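Late in both earlier runs Ej was still climbing, well after the feed of Dz had stopped, so a late slope was what I could read from them and carry to the new flasks.

| setting | cedar | oak | winter | noon |
|---|---|---|---|---|
| Gy | 0.25 M | 1 M | 0.50 M | 0.50 M |
| Ry | 0.25 M | 1 M | 0.50 M | 0.50 M |
| Dz | 1.1 equiv (fed, over 12 s) | 1.1 equiv (fed, over 12 s) | 1.10 equiv (fed, over 12 s) | 1.10 equiv (fed, over 12 s) |
| Qa | 0.2 mol% | 0.2 mol% | 0.2 mol% | 0.2 mol% |
| temperature | 10 °C | 25 °C | 15 °C | 35 °C |
| remark | run made earlier; the fed solution adds 0.50 times the starting volume | run made earlier; the fed solution adds 0.50 times the starting volume | the fed solution adds 0.50 times the starting volume | the fed solution adds 0.50 times the starting volume |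
| time |  |  | 3.0 min | 3.0 min |

| run | time / s | Ej / % |
|---|---|---|
| cedar | 10.0 | 0.1 |
| cedar | 15.0 | 0 |
| cedar | 30.0 | 0.6 |
| cedar | 50.0 | 1.4 |
| cedar | 60.0 | 1.1 |
| cedar | 80.0 | 2.5 |
| cedar | 120 | 3.3 |
| oak | 10.0 | 1.1 |
| oak | 20.0 | 4.1 |
| oak | 30.0 | 6.5 |
| oak | 40.0 | 8.7 |
| oak | 50.0 | 10.4 |
| oak | 60.0 | 12.0 |
| oak | 80.0 | 15.2 |

(each reading ± 0.3 percentage points)

- Qa is single-handed; Gy and Ry are mirror images of each other, charged as a racemate, each of them at the stated concentration
- charges are per starting volume, the dose included; the dosed solution carries all of it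

1. the flask with the highest amount of Ej, in percent of the Gy and Ry together charged ("all alike" if they lie within 1.5 percentage points) (winter / noon / all alike)
2. final Ej, as a percentage of the Gy and Ry together charged, in winter
3. final Ej, as a percentage of the Gy and Ry together charged, in noon

I took r as the gain of Ej per second, as a fraction of the Gy and Ry charged, between the third and last readings of each run.

r(cedar) = 3.00 × 10⁻⁴ s⁻¹

r(oak) = 0.00174 s⁻¹

These two runs differ in both the concentration c of Gy and the temperature. I took the binding of Qa to substrate as fast and in balance at each moment, which leaves two versions I could solve. If Qa sits wholly on substrate, r goes as c, since Dz and Qa are both charged in proportion to c. If Qa stays mostly free, r goes as c squared. The free version leaves 0.362 for the warming from cedar to oak, a factor below one for a rise in temperature, and I rejected it. The bound version leaves 1.45. This is my warming factor f, the oak-to-cedar ratio of late slopes with concentration divided out once; it is a reading and carries the scatter of those slopes. I placed the real flask near the bound end.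

Scaling cedar's slope by c, and by f raised to the fraction of the cedar-to-oak temperature span covered, then running it over the 168 s after the feed, I reckoned:

winter: r = 6.79 × 10⁻⁴ s⁻¹, Ej = 11.4%

noon: r = 0.00111 s⁻¹, Ej = 18.7%

The forecast named noon, with 12% in winter and 26% in noon, arguing “so the concentration order must be lower”. My noon figure was lower than its figure.

The flasks gave noon as the highest, the flask the forecast had named, with 11.1% in winter and 21.4% in noon, and noon stood 2.7 percentage points above my line.

    Qa + Gy ⇌ Ji (K = 13.0 M⁻¹, k = 130 M⁻¹ s⁻¹, Ea = 52.0 kJ mol⁻¹, ΔH = −14.0 kJ mol⁻¹)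
    Qa + Ry ⇌ Ly (K = 34.0 M⁻¹, k = 230 M⁻¹ s⁻¹, Ea = 41.0 kJ mol⁻¹, ΔH = 2.00 kJ mol⁻¹)
    Dz + Ji → Qa + Ej (k = 41.0 M⁻¹ s⁻¹, Ea = 50.0 kJ mol⁻¹)
    Dz + Ly → Qa + Ty (k = 18.0 M⁻¹ s⁻¹, Ea = 55.0 kJ mol⁻¹)
    2 Qa → Rx (k = 25.0 M⁻¹ s⁻¹, Ea = 47.0 kJ mol⁻¹)
    Gy ⇌ Ry (k = 0.0500 s⁻¹, Ea = 85.0 kJ mol⁻¹)
    (constants at 35 °C)

The bound version behind f = 1.45 came close in winter: at 3.00 min, Ly held 64.4% of the catalyst charged and Ji 22.9%, against 10.8% as free Qa and 1.89% as Rx. So Ly is the resting state in winter. In noon, with the reaction of Qa + Ry to Ly struck out both ways, Ej reached 49.1% instead of 21.4%, the largest single effect. For the winter flask with 0.05 mol% of Qa, my winter line, which carries f, cut in proportion to Qa gives 2.85%; that flask gave 3.25%.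

Readings and results were computed from invented constants; scatter was added.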